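## Retrosynthetic overview

- **Numbering (gmelinol):** C1H2–O2–C3H(Ar)–C3a(OH)–C4H2–O5–C6H(Ar)–C6aH. Ring A holds O2, ring B holds O5, and Ar = 3,4-dimethoxyphenyl.
- **Enabling feature:** C6a carries both C1 (the OCH2 of ring A) and the tertiary carbinol C3a, and it is α to C6. With C6 raised to a lactone carbonyl, C1=C6a is an acrylate, C3a a ketone and O2–C3–C3a an α-ketol. C6a–C3a (aldol) and C1–O2 (conjugate etherification) then both grow from one C=C.
- **Disconnections:** C6–H (hydride to an aryl oxocarbenium ion) and C6–Ar (aryllithium + lactone) lead back to a bicyclic hydroxylactone. Cutting C6a–C3a and C1–O2 together gives an acyclic (R)-ketol acrylate, which comes from a chloroketone plus acrylate, and the chloroketone from an (R)-mandelate.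
- **Ring order:** ring B closes first, then ring A, both in the flask of the key step. Afterwards ring B is only re-functionalised at C6.
- **Stereo logic:** C3 is set by a catalyst. C3 controls C3a and C6a (aryl exo). C6 is set last by hydride on the convex face, which puts the second aryl endo.

Key step: step 6

Remark: hemiketal 12 is drawn without configuration at C6 because it equilibrates with its open hydroxy ketone and this centre is erased in step 8. Gmelinol numbering is used in the text even where the systematic name of an intermediate numbers differently.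

## Route

Step 1
Reactants: 1 ethyl 2-(3,4-dimethoxyphenyl)-2-oxoacetate
Product: 2 ethyl (R)-2-(3,4-dimethoxyphenyl)-2-hydroxyacetate
Conditions: RuCl(p-cymene)[(S,S)-TsDPEN] (0.5 mol%), HCO2H/Et3N 5:2, EtOAc, 25 °C
Reagents that add atoms: none
Why: Noyori–Ikariya asymmetric transfer hydrogenation of an aryl α-keto ester, in which the aryl/η6-arene CH–π contact fixes the hydride face, so that the (S,S) ligand should set C3 as R (same spatial sense as (S)-1-arylethanols, descriptor changed by the ester priority).

Step 2
Reactants: 2 ethyl (R)-2-(3,4-dimethoxyphenyl)-2-hydroxyacetate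
Product: 3 ethyl (R)-2-[(tert-butyldimethylsilyl)oxy]-2-(3,4-dimethoxyphenyl)acetate
Conditions: TBSCl, imidazole, DMF, 23 °C
Reagents that add atoms: tert-butyldimethylsilyl chloride, CC(C)(C)[Si](C)(C)Cl
Why: Standard imidazole-promoted silylation of a secondary alcohol masks O2 against the carbenoid and carboxylate steps and touches no stereocentre.

Step 3
Reactants: 3 ethyl (R)-2-[(tert-butyldimethylsilyl)oxy]-2-(3,4-dimethoxyphenyl)acetate, 4 chloroiodomethane
Product: 5 (R)-1-[(tert-butyldimethylsilyl)oxy]-3-chloro-1-(3,4-dimethoxyphenyl)propan-2-one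
Conditions: 4 (3 equiv), MeLi·LiBr (2.8 equiv), THF/Et2O, −78 °C; AcOH quench at −78 °C
Reagents that add atoms: chloroiodomethane (4), ClCI
Why: Acylation of chloromethyllithium by an ester (halomethyllithium homologation with in situ carbenoid generation), in which the tetrahedral lithium adduct survives at −78 °C until the acidic quench, so that a single CH2Cl (the future C4) enters and the fast addition outruns deprotonation at C3.

Step 4
Reactants: 5 (R)-1-[(tert-butyldimethylsilyl)oxy]-3-chloro-1-(3,4-dimethoxyphenyl)propan-2-one, 6 potassium acrylate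
Product: 7 (R)-3-[(tert-butyldimethylsilyl)oxy]-3-(3,4-dimethoxyphenyl)-2-oxopropyl acrylate
Conditions: 6 (1.3 equiv), NaI (10 mol%), BHT (1 mol%), DMF, 0 °C → 23 °C
Reagents that add atoms: potassium acrylate (6), C=CC(=O)[O-].[K+]
Why: SN2 displacement at an α-halo ketone by a carboxylate with Finkelstein assistance (phenacyl-ester type esterification) forms the C4–O5 bond under nearly neutral conditions that leave C3 and the acrylate double bond untouched.

Step 5
Reactants: 7 (R)-3-[(tert-butyldimethylsilyl)oxy]-3-(3,4-dimethoxyphenyl)-2-oxopropyl acrylate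
Product: 8 (R)-3-(3,4-dimethoxyphenyl)-3-hydroxy-2-oxopropyl acrylate
Conditions: HF·pyridine, THF, 0 °C; pH 7 buffer work-up; used at once
Reagents that add atoms: none
Why: Fluoride-mediated desilylation under mildly acidic conditions frees O2–H without base, so that the configurationally labile benzylic ketol centre and the primary acrylate should stay in place.

Step 6
Reactants: 8 (R)-3-(3,4-dimethoxyphenyl)-3-hydroxy-2-oxopropyl acrylate
Product: 10 (3aS,4R,6aS)-4-(3,4-dimethoxyphenyl)-3a-hydroxytetrahydro-1H,3H-furo[3,4-c]furan-1-one, via methylene hydroxylactone 9 (not isolated)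
Conditions: DABCO (1.0 equiv), BHT (1 mol%), MeCN (0.02 M), 23 °C, Ar
Reagents that add atoms: none
Why: Proposed new method: DABCO adds to the acrylate terminus C1, the ammonium enolate carbon C6a attacks the ketone C3a to close lactone ring B, and the benzylic oxygen O2 then takes C1 with loss of DABCO, either by direct displacement of the ammonium or through E1cB to 9 and oxa-Michael addition, so that 8 is isomerised to 10 without any added atom. The closest known reaction types are the amine-mediated intramolecular Morita–Baylis–Hillman lactonisation of acrylates of α-hydroxy aldehydes and the base-catalysed oxa-Michael addition of alcohols to α-methylene-γ-butyrolactones; new are the ketone acceptor and the merger of both events in one flask. Ring B closes in the 5-(enolendo)-exo-trig mode, formally disfavoured but the mode of those lactonisations and of Lacey–Dieckmann tetronate closures, and ring A closes 5-exo-tet at CH2–N+ (or 5-endo-trig on 9). C3a is controlled by C3: the O2–H···O=C3a hydrogen bond holds both oxygens syn-coplanar as in a Cram chelate, the enolate comes in anti to the aryl group and gives 3aS with OH cis to the aryl, which is also the thermodynamic exo-aryl isomer that the reversible steps can funnel to. C6a is fixed when the last enolate or ammonium stage is resolved on a bicyclo[3.3.0] frame, where only the cis ring fusion (H-6a cis to 3a-OH) is accessible. The step needs C–C before C–O bond formation, attack on the ketone rather than proton loss at C3, and no acyl shift: O2 can reach C1 only through an eight-membered ring until C6a–C3a exists, the ketone is activated by two α-oxygens and the hydrogen bond, and a weakly basic amine in dilute aprotic medium keeps C3–H and the primary ester in place.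

Step 7
Reactants: 10 (3aS,4R,6aS)-4-(3,4-dimethoxyphenyl)-3a-hydroxytetrahydro-1H,3H-furo[3,4-c]furan-1-one, 11 4-bromo-1,2-dimethoxybenzene
Product: 12 (3aS,4R,6aS)-1,4-bis(3,4-dimethoxyphenyl)tetrahydro-1H,3H-furo[3,4-c]furan-1,3a-diol (hemiketal, both anomers)
Conditions: 11 (2.4 equiv), n-BuLi (2.3 equiv), THF, −78 °C; then 10, −78 °C; AcOH quench at −78 °C
Reagents that add atoms: 4-bromo-1,2-dimethoxybenzene (11, used as its aryllithium), COc1ccc(Br)cc1OC
Why: Mono-addition of an aryllithium to a γ-lactone (the lactol synthesis used for C-aryl glycosides), with the first equivalent spent on the tertiary OH and the tetrahedral adduct stable at −78 °C, gives the hemiketal whose new C6 centre need not be controlled.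

Step 8
Reactants: 12 (3aS,4R,6aS)-1,4-bis(3,4-dimethoxyphenyl)tetrahydro-1H,3H-furo[3,4-c]furan-1,3a-diol
Product: 14 (+)-gmelinol, via oxocarbenium ion 13 (not isolated)
Conditions: Et3SiH (4 equiv), BF3·OEt2 (1.5 equiv), CH2Cl2, −78 °C → −50 °C; Et3N, then aq NaHCO3
Reagents that add atoms: none
Why: Ionic hydrogenation of an aryl hemiketal (silane/Lewis acid lactol reduction): the veratryl-stabilised oxocarbenium ion 13 forms far below the temperature at which the benzylic ethers ionise and takes hydride on the convex face of the cis-bicyclo[3.3.0] frame, the face of H-6a and 3a-OH, so that H-6 ends cis to H-6a and the aryl group endo (6R).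

## Compound list

1 | ethyl 2-(3,4-dimethoxyphenyl)-2-oxoacetate | CCOC(=O)C(=O)c1ccc(OC)c(OC)c1 | starting material
2 | ethyl (R)-2-(3,4-dimethoxyphenyl)-2-hydroxyacetate | CCOC(=O)[C@H](O)c1ccc(OC)c(OC)c1 | intermediate
3 | ethyl (R)-2-[(tert-butyldimethylsilyl)oxy]-2-(3,4-dimethoxyphenyl)acetate | CCOC(=O)[C@H](O[Si](C)(C)C(C)(C)C)c1ccc(OC)c(OC)c1 | intermediate
4 | chloroiodomethane | ClCI | starting material
5 | (R)-1-[(tert-butyldimethylsilyl)oxy]-3-chloro-1-(3,4-dimethoxyphenyl)propan-2-one | ClCC(=O)[C@H](O[Si](C)(C)C(C)(C)C)c1ccc(OC)c(OC)c1 | intermediate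
6 | potassium acrylate | C=CC(=O)[O-].[K+] | starting material
7 | (R)-3-[(tert-butyldimethylsilyl)oxy]-3-(3,4-dimethoxyphenyl)-2-oxopropyl acrylate | C=CC(=O)OCC(=O)[C@H](O[Si](C)(C)C(C)(C)C)c1ccc(OC)c(OC)c1 | intermediate
8 | (R)-3-(3,4-dimethoxyphenyl)-3-hydroxy-2-oxopropyl acrylate | C=CC(=O)OCC(=O)[C@H](O)c1ccc(OC)c(OC)c1 | intermediate
9 | (S)-4-[(R)-(3,4-dimethoxyphenyl)(hydroxy)methyl]-4-hydroxy-3-methylenedihydrofuran-2(3H)-one | COc1ccc([C@@H](O)[C@@]2(O)COC(=O)C2=C)cc1OC | intermediate
10 | (3aS,4R,6aS)-4-(3,4-dimethoxyphenyl)-3a-hydroxytetrahydro-1H,3H-furo[3,4-c]furan-1-one (cis-fused, aryl exo and cis to OH) | COc1ccc([C@H]2OC[C@@H]3C(=O)OC[C@]23O)cc1OC | intermediate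
11 | 4-bromo-1,2-dimethoxybenzene | COc1ccc(Br)cc1OC | starting material
12 | (3aS,4R,6aS)-1,4-bis(3,4-dimethoxyphenyl)tetrahydro-1H,3H-furo[3,4-c]furan-1,3a-diol (hemiketal, C6 of gmelinol numbering undefined) | COc1ccc([C@H]2OC[C@@H]3C(O)(c4ccc(OC)c(OC)c4)OC[C@]23O)cc1OC | intermediate
13 | bicyclic 6-aryl oxocarbenium ion formed from 12 by loss of the hemiketal OH (C3, C3a, C6a as in 12) | COc1ccc([C@H]2OC[C@@H]3C(c4ccc(OC)c(OC)c4)=[O+]C[C@]23O)cc1OC | intermediate
14 | (+)-gmelinol, (3R,3aS,6R,6aR)-3,6-bis(3,4-dimethoxyphenyl)tetrahydro-1H,3H-furo[3,4-c]furan-3a-ol | COc1ccc([C@H]2OC[C@@H]3[C@H](c4ccc(OC)c(OC)c4)OC[C@]23O)cc1OC | target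

## Step count

- Total step count: 8
- Longest linear sequence: 8 (1 → 14)

## Steps most likely to fail

**1. Step 6.**
- What may go wrong: the ammonium enolate may be protonated faster than it attacks the ketone. The acrylate may shift to the benzylic oxygen. Enolisation at C3 may erode the configuration. The facial selectivity at the ketone may be poor.
- Fallback (known reactions, stoichiometric sulfur relay in place of amine catalysis): it sets out from 8. PhSMgBr (from PhSH and EtMgBr, 2.2 equiv, CH2Cl2, −78 °C → 0 °C) carries out a thia-Michael/aldol tandem reaction on the magnesium-chelated ketol. This should give the phenylthiomethyl hydroxylactone F1. MeOTf methylates sulfur to the S-methylsulfonium triflate F2. K2CO3 in MeCN then expels the sulfide to 9, which closes by oxa-Michael addition and comes back to the route at 10.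

**2. Step 8.**
- What may go wrong: the oxocarbenium ion may lose H-6a to an enol ether that dehydrates to a furan. Hydride may arrive from the concave face. The Lewis acid may epimerise or over-reduce the benzylic ethers.
- Fallback (syn hydrogenation in place of ionic reduction): it sets out from 12. MsCl/Et3N in CH2Cl2 at −20 °C dehydrates the hemiketal under basic conditions to the C6=C6a enol ether F3. Hydroxyl-directed hydrogenation with [Ir(cod)(PCy3)(py)]PF6 and H2 in CH2Cl2 adds both hydrogens on the face of 3a-OH. H-6 and H-6a then end cis to the OH, and the sequence comes back to the route at 14.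

**3. Step 7.**
- What may go wrong: the aryllithium may enolise the lactone at C6a, with β-elimination of O2 and opening of ring A. Early collapse of the adduct may allow a second aryl addition. The open keto alkoxide may undergo retro-aldol cleavage.
- Fallback (acyl transfer through a chelated amide in place of direct lactone addition): it sets out from 10. MeNH(OMe)·HCl with AlMe3 in CH2Cl2 opens the lactone to the Weinreb amide F4. The aryllithium from 11 (3.3 equiv, THF, −78 °C) adds once to the chelated amide. The hydroxy ketone set free on quench closes and comes back to the route at 12.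

## Further compounds

F1 | step 6 | (4S)-4-[(R)-(3,4-dimethoxyphenyl)(hydroxy)methyl]-4-hydroxy-3-[(phenylthio)methyl]dihydrofuran-2(3H)-one | COc1ccc([C@@H](O)[C@@]2(O)COC(=O)C2CSc3ccccc3)cc1OC
F2 | step 6 | S-methylsulfonium triflate of F1 | COc1ccc([C@@H](O)[C@@]2(O)COC(=O)C2C[S+](C)c3ccccc3)cc1OC.[O-]S(=O)(=O)C(F)(F)F
F3 | step 8 | (3R,3aS)-3,6-bis(3,4-dimethoxyphenyl)-3,4-dihydro-1H-furo[3,4-c]furan-3a-ol (C6=C6a enol ether) | COc1ccc([C@H]2OCC3=C(c4ccc(OC)c(OC)c4)OC[C@]23O)cc1OC
F4 | step 7 | (3S,4S,5R)-5-(3,4-dimethoxyphenyl)-4-hydroxy-4-(hydroxymethyl)-N-methoxy-N-methyltetrahydrofuran-3-carboxamide | COc1ccc([C@H]2OC[C@H](C(=O)N(C)OC)[C@]2(O)CO)cc1OC
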